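| setting | east | west | violet | green | blue | ochre |
|---|---|---|---|---|---|---|
| first end groups | 0.067 M | 0.067 M | 0.067 M | 0.067 M | 0.067 M (fed, over 6.0 min) | 0.067 M |
| second end groups | 1.02 equiv | 0.51 equiv | 1.02 equiv (fed, over 6.0 min) | 1.02 equiv (in portions, 2, over 6.0 min) | 1.02 equiv | 1.02 equiv |
| remark | run made earlier | run made earlier | all else is in the flask from the start; the feed brings no volume worth counting | first portion at the start, last at 6.0 min | all else is in the flask from the start; the feed brings no volume worth counting | everything together at the start |
| time |  |  | 8.0 min | 8.0 min | 8.0 min | 8.0 min |

- east (time / min: links / %, first end groups / %): 2.00: 79.2, 14.4; 4.00: 84.7, 6.2; 6.00: 84.6, 7.5; 8.00: 86.8, 7.9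
- west (time / min: links / %, first end groups / %): 0.333: 26.3, 66.6; 0.833: 39.0, 51.5; 1.50: 44.7, 41.4; 2.50: 47.7, 33.9

(readings scatter by 1 percentage point)



* which flask leads in amount of links, in percent of the first end groups charged ("all alike" within 1.5 percentage points) (violet / green / blue / ochre / all alike)
* how much links is there at the end, in percent of the first end groups charged: violet
* how much links is there at the end, in percent of the first end groups charged: green
* how much links is there at the end, in percent of the first end groups charged: blue
* how much links is there at the end, in percent of the first end groups charged: ochre

Add the links and the unreacted first end groups of the west run at 2.50 min, and 18.4% of your charge is left over as neither, so some waste runs beside the coupling. I read that waste as first end groups meeting one another, which makes its rate follow the square of the fraction still unreacted. The mean of that square over the west readings is 0.283, and dividing the lost share by this mean and by the time gives 0.261 min⁻¹, which I call the waste rate, the fraction of the charge lost per minute while the whole charge stands unreacted.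

West made links at 0.790 min⁻¹ up to its first reading, faster than that waste, so I expect ochre, which is the east recipe, to repeat the 86.8% of east. In violet the feed brings second end groups at 0.170 min⁻¹, slower than west's opening coupling, so as an assumption drawn from the start of the feed I let each second end group couple as it arrives, and the waste starts 1.54 times as fast as the feed. If first end groups fall in a straight line toward zero, the square averages a third of its starting value, which slows the waste to a mean of 0.0870 min⁻¹. The links in violet then keep a share of 66.2%, below ochre. The straight line and the coupling on arrival are the rough steps here.

The forecast names ochre as leader, with 53% for violet, 58% for green, 72% for blue and 86% for ochre, and says: “Violet keeps A high without partner, so it self-reacts heavily”. For violet my share stands above its figure.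

The flasks give 62.5% in violet, 68.6% in green, 77.3% in blue and 85.1% in ochre, so ochre leads.

    first end groups + second end groups ⇌ links + released group (K = 121, k = 0.702 M⁻¹ s⁻¹)
    second end groups ⇌ dormant form (K = 1.86, k = 0.00127 s⁻¹)
    2 first end groups → self-condensation product (k = 0.0341 M⁻¹ s⁻¹)

Violet's 62.5% lies 3.7 percentage points below the 66.2% reckoned from the waste rate. The gap of 23 points between ochre and violet shrinks to 1.9 points in the run without the loss of two first end groups to self-condensation product, the largest single effect on that gap. Carried to blue, where [first end groups] averages 0.00792 M over the feed, the waste rate 0.261 min⁻¹ scaled by the square of that mean against the charge gives 2.19% lost during the feed, and blue holds 2.94% as self-condensation product at 6.00 min.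

The data are simulated from invented constants; the scatter is artificial.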